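## Retrosynthetic overview

1. The target is an oplopane, a ring-contracted cadinane. Late operations: C9 enoate ester, C9 allylic hydroxylation, C4 acetate, C4 ketone reduction.
2. The cyclopentanone with its C3 ketone and C4 oxygen comes from a 1,2-acyl-shift ring contraction (six → five) of a 3-oxo-4,5-epoxycadinane, mirroring the presumed cadinane → oplopane biogenesis.
3. The cadina-4,10(14)-diene comes from a cationic annulation: the C4–C5–C6 allyl cation of a limonene-derived p-menthadienol is captured at C6 by an isovaleraldehyde enol silane, then cation–olefin (carbonyl-ene) closure with loss of a C14 proton.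
4. Ring order: ring A is bought as a six-membered ring; ring B is formed in step 2; ring A is contracted to the cyclopentanone in step 6.

Assumption: commercial (+)-p-mentha-2,8-dien-1-ol (4R, drawn as 1S,4R) is used, its C1 configuration being lost on ionisation so either epimer serves; (E)-3-methylpent-2-enoic acid and (S)-2-methylbutanoic acid are taken as catalogue compounds.

Numbering: cadinane numbering throughout. Ring A = C1–C6 (C15 on C4). Ring B = C1, C6–C10 (C14 on C10, isopropyl on C7). After contraction ring A is C1, C2, C3, C5, C6 and C4–C15 is the side chain on C5. β = face of H-1, α = face of H-6.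

## Route

Step 1
Reactants: 1 3-methylbutanal (isovaleraldehyde)
Product: 2 trimethyl[(3-methylbut-1-en-1-yl)oxy]silane (E/Z mixture)
Conditions: Me3SiCl, Et3N, DMF, 90 °C; distil
Reagents that add atoms: chlorotrimethylsilane, C[Si](C)(C)Cl
Why: Amine-mediated O-silylation of the aldehyde enol (silyl enol ether formation); the E/Z ratio is unimportant because the enol carbon bonds through an open transition state in step 2.

Step 2
Reactants: 3 (1S,4R)-p-mentha-2,8-dien-1-ol; 2 trimethyl[(3-methylbut-1-en-1-yl)oxy]silane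
Product: 5 trans-fused cadina-4,10(14)-dien-8β-ol (H-1 β, H-6 α, 7α-isopropyl, 8β-OH, both equatorial), via seco-aldehyde 4 (not isolated)
Conditions: 2 (1.3 equiv), Me3SiOTf (10 mol %), CH2Cl2, −78 °C; then MeAl(OAr)2 (Ar = 2,6-di-tert-butyl-4-methylphenyl, 2.5 equiv, toluene solution), −78 → −20 °C; 1 M HCl work-up
Reagents that add atoms: none
Why: Proposed new method: ionisation of the tertiary allylic alcohol gives the p-menthadienyl (C4–C5–C6) cation, which the enol silane captures at C6 anti to the isopropenyl group as in the Friedel–Crafts allylations of this cation used for cannabidiol (Mukaiyama-type SN1 alkylation; an open antiperiplanar transition state with isopropyl turned away from C1 sets C7), and the resulting α-branched aldehyde closes ring B by a Lewis-acid type 2 carbonyl-ene (Prins) reaction through an all-equatorial chair in which the bulky aluminium phenoxide holds the complexed oxygen equatorial (8β-OH) and the developing C10 cation loses a C14 proton to give the exocyclic methylene.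

Step 3
Reactants: 5 cadina-4,10(14)-dien-8β-ol; 6 (S)-2-methylbutanoic acid
Product: 7 cadina-4,10(14)-dien-8β-yl (S)-2-methylbutanoate
Conditions: DCC, DMAP (10 mol %), CH2Cl2, 0 °C → rt
Reagents that add atoms: none
Why: Steglich esterification of the equatorial secondary alcohol; no stereocentre is formed and the α-alkyl acid does not epimerise under carbodiimide activation.

Step 4
Reactants: 7 cadina-4,10(14)-dien-8β-yl (S)-2-methylbutanoate
Product: 8 3-oxocadina-4,10(14)-dien-8β-yl (S)-2-methylbutanoate
Conditions: Rh2(cap)4 (cap = caprolactamate, 1 mol %), t-BuOOH (70 % aq., 5 equiv), K2CO3 (0.5 equiv), CH2Cl2, rt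
Reagents that add atoms: tert-butyl hydroperoxide, CC(C)(C)OO
Why: Radical allylic C–H oxidation by t-BuOO• (Kharasch-type, dirhodium caprolactamate/TBHP): C3 is the only allylic methylene of the electron-rich trisubstituted olefin that can become a conjugated ketone, C9–H2 is deactivated by the adjacent acyloxy group, and H-1 and H-6 are hindered tertiary positions; no stereocentre is formed.

Step 5
Reactants: 8 3-oxocadina-4,10(14)-dien-8β-yl (S)-2-methylbutanoate
Product: 9 4β,5β-epoxy-3-oxocadin-10(14)-en-8β-yl (S)-2-methylbutanoate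
Conditions: t-BuOOH, benzyltrimethylammonium hydroxide (cat.), THF, 0 °C → rt
Reagents that add atoms: tert-butyl hydroperoxide, CC(C)(C)OO
Why: Weitz–Scheffer nucleophilic epoxidation touches only the enone (the isolated methylene is inert), with axial attack at C5 on the β face leading to the chair enolate; the C4/C5 configuration is erased in step 6.

Step 6
Reactants: 9 4β,5β-epoxy-3-oxocadin-10(14)-en-8β-yl (S)-2-methylbutanoate
Product: 10 8β-[(S)-2-methylbutanoyloxy]oplop-10(14)-ene-3,4-dione (trans-hydrindane, 5α-acetyl, H-5 β, largely enolised)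
Conditions: BF3·OEt2 (0.3 equiv), CH2Cl2, −40 → 0 °C; then NaOAc, MeOH/H2O
Reagents that add atoms: none
Why: Lewis-acid rearrangement of an α,β-epoxy ketone to a β-diketone by 1,2-acyl shift (semipinacol type): the C5–O bond, remote from the carbonyl, ionises while the acyl carbon C3 migrates from C4 to C5, contracting ring A to the cyclopentanone and turning C4 into the acetyl carbonyl; C5 then settles by enolisation into the trans (5α-acetyl) arrangement of the target.

Step 7
Reactants: 10 8β-[(S)-2-methylbutanoyloxy]oplop-10(14)-ene-3,4-dione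
Product: 11 (4R)-4-hydroxy-3-oxo-oplop-10(14)-en-8β-yl (S)-2-methylbutanoate
Conditions: NADP-dependent (R)-selective alcohol dehydrogenase from Lactobacillus kefir, NADP+ (cat.), MgCl2, i-PrOH/phosphate buffer pH 7 (1:9), 30 °C
Reagents that add atoms: none
Why: Ketoreductase-catalysed regio- and stereoselective monoreduction of a 2-substituted 1,3-diketone at its methyl ketone (anti-Prelog hydride delivery gives 4R), with the labile C5 centre settling trans under the dynamic conditions.

Step 8
Reactants: 11 (4R)-4-hydroxy-3-oxo-oplop-10(14)-en-8β-yl (S)-2-methylbutanoate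
Product: 12 (4R)-4-acetoxy-3-oxo-oplop-10(14)-en-8β-yl (S)-2-methylbutanoate
Conditions: Ac2O, pyridine, DMAP (cat.), CH2Cl2, 0 °C
Reagents that add atoms: acetic anhydride, CC(=O)OC(C)=O
Why: Standard O-acylation of the secondary alcohol, run cold and briefly to avoid β-elimination of the β-acetoxy ketone; no stereocentre is touched.

Step 9
Reactants: 12 (4R)-4-acetoxy-3-oxo-oplop-10(14)-en-8β-yl (S)-2-methylbutanoate
Product: 13 (4R)-4-acetoxy-9β-hydroxy-3-oxo-oplop-10(14)-en-8β-yl (S)-2-methylbutanoate
Conditions: SeO2 (0.3 equiv), t-BuOOH (3 equiv), CH2Cl2, rt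
Reagents that add atoms: tert-butyl hydroperoxide, CC(C)(C)OO
Why: Selenium dioxide allylic hydroxylation (ene reaction then [2,3]-sigmatropic shift) of the exocyclic methylene goes at the ring CH2 (C9) rather than the ring-fusion CH (C1) and delivers oxygen axially, giving the 9β-alcohol cis to the 8β-ester.

Step 10
Reactants: 13 (4R)-4-acetoxy-9β-hydroxy-3-oxo-oplop-10(14)-en-8β-yl (S)-2-methylbutanoate; 14 (E)-3-methylpent-2-enoic acid
Product: 16 (4R)-4-acetoxy-8β-[(S)-2-methylbutanoyloxy]-9β-[(E)-3-methylpent-2-enoyloxy]oplop-10(14)-en-3-one (CNP0124625.1), via mixed anhydride 15 (not isolated)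
Conditions: 14, 2,4,6-trichlorobenzoyl chloride, Et3N, THF, rt; filter, concentrate; then 13, toluene, 80 °C (no DMAP)
Reagents that add atoms: none
Why: Yamaguchi mixed-anhydride esterification run thermally without a nucleophilic catalyst, so that no acylpyridinium or vinylketene forms and the E geometry of the enoate is kept; no stereocentre is touched.

## Compound list

1 | 3-methylbutanal | CC(C)CC=O | starting material
2 | trimethyl[(3-methylbut-1-en-1-yl)oxy]silane (E/Z mixture) | CC(C)C=CO[Si](C)(C)C | intermediate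
3 | (1S,4R)-p-mentha-2,8-dien-1-ol | C[C@@]1(O)C=C[C@H](C(C)=C)CC1 | starting material
4 | (2S)-3-methyl-2-[(1R,6R)-3-methyl-6-(prop-1-en-2-yl)cyclohex-2-en-1-yl]butanal | O=C[C@@H](C(C)C)[C@@H]1C=C(C)CC[C@H]1C(C)=C | intermediate
5 | cadina-4,10(14)-dien-8β-ol (H-1 β, H-6 α, 7α-isopropyl) | C=C1[C@@H]2CCC(C)=C[C@H]2[C@H](C(C)C)[C@@H](O)C1 | intermediate
6 | (S)-2-methylbutanoic acid | CC[C@H](C)C(=O)O | starting material
7 | cadina-4,10(14)-dien-8β-yl (S)-2-methylbutanoate | C=C1[C@@H]2CCC(C)=C[C@H]2[C@H](C(C)C)[C@@H](OC(=O)[C@@H](C)CC)C1 | intermediate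
8 | 3-oxocadina-4,10(14)-dien-8β-yl (S)-2-methylbutanoate | C=C1[C@@H]2CC(=O)C(C)=C[C@H]2[C@H](C(C)C)[C@@H](OC(=O)[C@@H](C)CC)C1 | intermediate
9 | 4β,5β-epoxy-3-oxocadin-10(14)-en-8β-yl (S)-2-methylbutanoate | C=C1[C@@H]2CC(=O)[C@@]3(C)O[C@H]3[C@H]2[C@H](C(C)C)[C@@H](OC(=O)[C@@H](C)CC)C1 | intermediate
10 | 8β-[(S)-2-methylbutanoyloxy]oplop-10(14)-ene-3,4-dione (5α-acetyl) | C=C1[C@@H]2CC(=O)[C@H](C(C)=O)[C@H]2[C@H](C(C)C)[C@@H](OC(=O)[C@@H](C)CC)C1 | intermediate
11 | (4R)-4-hydroxy-3-oxo-oplop-10(14)-en-8β-yl (S)-2-methylbutanoate | C=C1[C@@H]2CC(=O)[C@H]([C@@H](C)O)[C@H]2[C@H](C(C)C)[C@@H](OC(=O)[C@@H](C)CC)C1 | intermediate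
12 | (4R)-4-acetoxy-3-oxo-oplop-10(14)-en-8β-yl (S)-2-methylbutanoate | C=C1[C@@H]2CC(=O)[C@H]([C@@H](C)OC(C)=O)[C@H]2[C@H](C(C)C)[C@@H](OC(=O)[C@@H](C)CC)C1 | intermediate
13 | (4R)-4-acetoxy-9β-hydroxy-3-oxo-oplop-10(14)-en-8β-yl (S)-2-methylbutanoate | C=C1[C@@H]2CC(=O)[C@H]([C@@H](C)OC(C)=O)[C@H]2[C@H](C(C)C)[C@@H](OC(=O)[C@@H](C)CC)[C@H]1O | intermediate
14 | (E)-3-methylpent-2-enoic acid | CC/C(C)=C/C(=O)O | starting material
15 | (E)-3-methylpent-2-enoic 2,4,6-trichlorobenzoic anhydride | CC/C(C)=C/C(=O)OC(=O)c1c(Cl)cc(Cl)cc1Cl | intermediate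
16 | CNP0124625.1 | C=C1[C@@H]2CC(=O)[C@H]([C@@H](C)OC(C)=O)[C@H]2[C@H](C(C)C)[C@@H](OC(=O)[C@@H](C)CC)[C@H]1OC(=O)/C=C(\C)CC | target

## Step count and risks

Total steps: 10. Longest linear sequence: 10 (1 → 16; 9 from the terpene 3).

Step 2 is the most exposed step. C7 is set in an open transition state, the C10 cation may lose a ring proton instead of a C14 proton, and the equatorial 8β-OH depends on the bulky aluminium reagent. The fallback sets out from 3 and returns to the route at 5. Compound 3 is coupled under TiCl4/i-Pr2NEt in CH2Cl2 (second equivalent of TiCl4 to ionise 3, −78 → −20 °C) with the chlorotitanium enolate of (R)-4-benzyl-3-(3-methylbutanoyl)oxazolidin-2-one F1, itself made from (R)-4-benzyloxazolidin-2-one, n-BuLi and 3-methylbutanoyl chloride. The auxiliary then fixes C7 while the ring still fixes C6, giving the imide (R)-4-benzyl-3-{(2S)-3-methyl-2-[(1R,6R)-3-methyl-6-(prop-1-en-2-yl)cyclohex-2-en-1-yl]butanoyl}oxazolidin-2-one F2. LiBH4 in wet THF releases the auxiliary and gives (2S)-3-methyl-2-[(1R,6R)-3-methyl-6-(prop-1-en-2-yl)cyclohex-2-en-1-yl]butan-1-ol F3. Dess–Martin oxidation gives aldehyde 4, now isolated and purified, which is cyclised with MeAl(OAr)2 in a separate operation to 5.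

Step 4 may suffer from hydrogen abstraction at the tertiary allylic H-6 and H-1 or at C9, giving peroxides or the wrong ketone. The fallback sets out from 7 and returns at 8, replacing radical oxidation by an ene-type hydroxylation. SeO2 (0.5 equiv) with t-BuOOH in CH2Cl2 at 0 °C is stopped once 7 is consumed; the trisubstituted ring A olefin reacts faster than the ester-deactivated methylene and is hydroxylated at the ring CH2 on its more substituted end. This gives 3β-hydroxycadina-4,10(14)-dien-8β-yl (S)-2-methylbutanoate F4, which MnO2 in CH2Cl2 oxidises to enone 8.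

Step 6 may fail because the migration terminus C5 is only secondary. Competing paths are C4–O cleavage with hydride shift to a cyclohexane-1,3-dione, methyl shift, or fluoride capture.

Further compounds

F1 | step 2 | (R)-4-benzyl-3-(3-methylbutanoyl)oxazolidin-2-one | CC(C)CC(=O)N1[C@H](Cc2ccccc2)COC1=O
F2 | step 2 | (R)-4-benzyl-3-{(2S)-3-methyl-2-[(1R,6R)-3-methyl-6-(prop-1-en-2-yl)cyclohex-2-en-1-yl]butanoyl}oxazolidin-2-one | O=C([C@@H](C(C)C)[C@@H]1C=C(C)CC[C@H]1C(C)=C)N1[C@H](Cc2ccccc2)COC1=O
F3 | step 2 | (2S)-3-methyl-2-[(1R,6R)-3-methyl-6-(prop-1-en-2-yl)cyclohex-2-en-1-yl]butan-1-ol | OC[C@@H](C(C)C)[C@@H]1C=C(C)CC[C@H]1C(C)=C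
F4 | step 4 | 3β-hydroxycadina-4,10(14)-dien-8β-yl (S)-2-methylbutanoate | C=C1[C@@H]2C[C@@H](O)C(C)=C[C@H]2[C@H](C(C)C)[C@@H](OC(=O)[C@@H](C)CC)C1
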